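## The problem

The target is a 14-membered macrolactone. The ring runs from the carbonyl carbon C1 through C13 to the ring oxygen, and C13 carries the C14–C22 side chain. There are five stereocenters: C5, C9 and C13 in the ring, and the syn-1,3-diol C19/C21 in the side chain. C5, C9 and C13 are 1,5-related across the sp2 carbons C7 and C11, so none can control another and each has to come from a reagent or from the chiral pool; only C21 can control C19. The (E)-trisubstituted C6=C7 alkene (methyl on C7) needs secure geometry, and C11 and C15 each carry an exocyclic methylene. Sensitive features are the allylic C5 carbinol (ionisation in acid), the 1,1-disubstituted alkenes (migration with acid or metal hydrides), the 5-hydroxy ester (acyl transfer from O13 to O5) and any β-oxygenated carbonyl intermediate around C13 (elimination). The key step is possible because C2 and C3 are unsubstituted methylenes next to C1. The ring can therefore be closed by joining C2 and C3 as a temporary enoate double bond, which is afterwards the only electron-poor alkene and can be reduced alone. One hazard shapes the plan: both exocyclic methylenes are homoallylic to O13, so an acrylate on O13 could also close a six-membered unsaturated lactone with either of them. C11 and C15 are therefore carried at the ketone oxidation level through the ring closure.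

## Retrosynthesis

**Endgame.** Target 38 is traced back to its tetrakis-silyl ether 37 (Si–O bonds only), and 37 to the 2,3-unsaturated lactone 36 by adding back the C2=C3 double bond. The forward step must deliver hydride to one alkene out of four. This is feasible because C2=C3 is the only conjugated one, which is the reason for closing the ring there.

**The two methylene groups.** In 36 the C11=CH2 and C15=CH2 bonds are cut back to the ketones of diketo lactone 35. A precursor with both methylenes already in place was considered first. Each of them sits in a homoallyl relationship to O13, and ruthenium carbenes close acrylates of such alcohols to 5,6-dihydropyran-2-ones readily, so a small-ring pathway would compete with the macrocyclisation. With ketones at C11 and C15 this pathway does not exist. The cost is a late double methylenation, which must be non-basic because C13 is β to both carbonyls.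

**Key disconnection, C2=C3.** Lactone 35 is opened at C2=C3 to the acyclic acrylate 34. The neighbouring cut at O13–C1 (lactonisation) would require a C1 acid carried in masked form from the start and activation against a hindered carbinol. The C2=C3 cut lets C1–C2 arrive as acryloyl chloride 32 and C3–C4 as the allyl group that is introduced together with the C5 stereocenter. Precursor 34 is open-chain and has only two alkenes able to undergo metathesis. The forward reaction must join these two monosubstituted alkenes and leave the trisubstituted C6=C7 alone.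

**Ester and carbonyl unmasking.** Acrylate 34 comes from bis-dithiane acrylate 33 by hydrolysis of two thioacetals, and 33 from alcohol 31 and 32 by acylation of O13. Acylating before unmasking means the β-acyloxy ketone never meets an amine base.

**C10–C11 and C11–C12.** Alcohol 31 is cut on both sides of C11 into 2-silyl-1,3-dithiane 13 and the epoxides 10 (C3–C10) and 27 (C12–C22). C11 acts as a carbonyl dianion equivalent. A 1,4 carbon-to-oxygen silyl shift after the first epoxide opening puts the silyl group on O9 and leaves O13 as the only free hydroxyl. No protecting-group step is therefore needed to single out the acylation site. The forward step requires that the silyl shift starts only after epoxide 10 is consumed, which is solvent-controlled. Reagent 13 is made from 1,3-dithiane 11.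

**Side-chain epoxide 27.** The C14–C15 bond is cut to dithiane 24 and (R)-epichlorohydrin 1; C15 is again an acyl anion and C13 takes its configuration from 1. Dithiane 24 goes back through dioxolane 23 and syn-diol 22 to hydroxy ketone 19. Ketone 19 is cut at C18–C19 into Weinreb amide 15 and the chloride 16 (via its Grignard reagent). Amide 15 comes from ethyl (S)-3-hydroxybutanoate 14, which supplies C21. C19 is set from C21 by a chelate-controlled 1,3-syn reduction.

**Ring-side epoxide 10.** Silyl ether 10 comes from alcohol 9, which is cut at C4–C5 to the epoxy enal 7. Asymmetric allylboration sets C5 and brings the C3 vinyl group at once. Enal 7 goes back via the allylic alcohol 6 to chloro diol 5, which is cut at C5–C6 and at C7–CH3 to the alkynol 2. Carboalumination of a terminal alkyne is chosen over an olefination of a methyl ketone because it fixes the E geometry by mechanism. Alkynol 2 is cut at C7–C8 into acetylene and epichlorohydrin 1, which supplies C9.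

## Roads not taken

**Alternative 1:** The cuts at C10–C11 and C11–C12 become the centre of the synthesis, and the ring is closed later at O13–C1. Lithiated 13 opens the C1–C10 epoxide A2 (C1 as a PMB ether) at C10, silicon moves to O9, and the new anion opens the side-chain epoxide A3 at C12 to give A1.
- Merits: two C–C bonds in one flask, O9 and O13 differentiated, and a later lactonisation that is indifferent to every alkene, so the exocyclic methylenes can be in place early and no temporary unsaturation or reduction is needed.
- Weak points: after A1 the route still needs PMB removal, a two-stage oxidation of C1 beside an allylic silyl ether, carboxyl activation, high-dilution closure onto a carbinol flanked by the quaternary C11, and thioacetal removal and methylenation. The C1–C4 arm also cannot come from a simple allyl transfer, so C5 needs a longer construction.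
- Comparison: the same coupling is used here as step 14, so the difference lies only in how the ring is closed. Lactonisation is the more proven closure and needs no masking of C11 and C15. Against this the chosen plan offers C1–C2 from acryloyl chloride, C3–C4 from the allylboration that also sets C5, and a neutral ring closure with no oxidation-level changes at C1.

**Alternative 2:** The ring is cut at C6–C7 as an alkyne. The diyne ester A5 with two methyl-capped alkynes is closed by Mo(≡CC6H4OMe)(OSiPh3)3 to cycloalkyne A4.
- Merits: alkyne metathesis does not touch alkenes, so both exocyclic methylenes are true spectators. In chemoselectivity this is better than any alkene metathesis, including the chosen one.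
- Weak points: C6≡C7 must afterwards become the (E)-alkene with methyl on C7. Hydroxyl-directed trans-hydrostannation places tin on the alkyne carbon next to the directing carbinol, which is C6 when O5 directs, so the methyl would end on the wrong carbon. Direction from the homopropargylic O9 is less dependable. At least three steps follow ring closure, C5 needs its own asymmetric step in a separate acid fragment, and the alkylidyne is moisture-sensitive.
- Comparison: the chosen plan fixes the geometry and the methyl position of C6=C7 at the outset by carboalumination, and pays for its alkene metathesis by masking C11 and C15.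

**Alternative 3:** The ring is cut at C5–C6 together with C7–CH3. Ni(cod)2 (zerovalent nickel) and Me2Zn couple the aldehyde and the terminal alkyne of ynal ester A7 to give A6.
- Merits: ring, C5–C6 bond, C7 methyl and E geometry arise in one step. The ring-side fragment shrinks to a propargyl epoxide, which saves about four steps, so the step economy is better than in the chosen plan.
- Weak points: C5 is created during ring closure under the influence only of the remote C9 and of ring conformation, so its configuration is not predictable. Direct methyl transfer to the aldehyde and alkyne oligomerisation compete at high dilution. The zinc alkoxide at O5 is well placed to attack C1 and contract the ring.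
- Comparison: the chosen plan is longer on the ring side, but every stereocenter is set under reagent or chiral-pool control before the ring is closed, and the ring closure creates none.

Key step: step 17

Remark on the chemistry: carbons are numbered C1–C22 as in the macrolide; the alkene carbon lost as ethene in step 17 has no number; TBSO stands for tert-butyldimethylsilyloxy. Acetylene, (−)-B-methoxydiisopinocampheylborane and 2-(3-chloropropyl)-1,3-dioxolane are taken as commercial.

## Steps

Step 1
Reactants: 1 (R)-epichlorohydrin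
Product: 2 (2R)-1-chloropent-4-yn-2-ol
Conditions: HC≡CH, n-BuLi, THF, −78 °C; BF3·OEt2; then 1, −78 °C
Reagents that add atoms: acetylene C#C
Why: Yamaguchi–Hirao alkynylation: lithium acetylide opens the BF3-activated epoxide only at the unsubstituted ring carbon, so the C–O bond at the stereocenter is untouched and C9 keeps the configuration of 1.

Step 2
Reactants: 2
Product: 5 (2E,5R)-6-chloro-3-methylhex-2-ene-1,5-diol, via alkenylalane 3 (not isolated), via lithium alkenylalanate 4 (not isolated)
Conditions: Me3Al, Cp2ZrCl2 (25 mol %), CH2Cl2, 0 °C → rt; then n-BuLi, THF, −78 °C; (CH2O)n, −78 °C → rt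
Reagents that add atoms: trimethylaluminium C[Al](C)C; paraformaldehyde (as formaldehyde) C=O
Why: Negishi zirconium-catalysed carboalumination adds methyl and aluminium syn across the terminal alkyne with methyl on the internal carbon, which fixes the E geometry of C6=C7; the hydroxyl is carried as its aluminium alkoxide and the alanate is hydroxymethylated with retention to give C5.

Step 3
Reactants: 5
Product: 6 (2E)-3-methyl-4-[(2R)-oxiran-2-yl]but-2-en-1-ol
Conditions: K2CO3, MeOH, 0 °C → rt
Reagents that add atoms: none
Why: Intramolecular Williamson closure of the chlorohydrin; oxygen attacks the CH2Cl carbon, so the stereocenter is not involved and becomes the (R)-epoxide carbon C9.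

Step 4
Reactants: 6
Product: 7 (2E)-3-methyl-4-[(2R)-oxiran-2-yl]but-2-enal
Conditions: MnO2, CH2Cl2, rt
Reagents that add atoms: none
Why: Chemoselective allylic oxidation on a neutral solid surface, which should preserve the epoxide and the alkene geometry; the enal is used at once.

Step 5
Reactants: 7
Product: 9 (4S,5E)-6-methyl-7-[(2R)-oxiran-2-yl]hepta-1,5-dien-4-ol, via diisopinocampheylborinate 8 (not isolated)
Conditions: (−)-Ipc2BOMe, allylMgBr, Et2O, 0 °C → rt; then 7, −78 °C; NaOH, H2O2, 0 °C
Reagents that add atoms: allylmagnesium bromide C=CC[Mg]Br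
Why: Brown asymmetric allylboration through a chair transition state; the isopinocampheyl groups derived from (+)-α-pinene direct allyl to the Si face of the enal and should set C5 as S under reagent control, independent of the remote C9.

Step 6
Reactants: 9
Product: 10 tert-butyl(dimethyl){[(4S,5E)-6-methyl-7-[(2R)-oxiran-2-yl]hepta-1,5-dien-4-yl]oxy}silane
Conditions: TBSCl, imidazole, DMF, rt
Reagents that add atoms: tert-butyldimethylsilyl chloride CC(C)(C)[Si](C)(C)Cl
Why: Standard silylation of a secondary allylic alcohol under conditions that leave the terminal epoxide intact.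

Step 7
Reactants: 11 1,3-dithiane
Product: 13 2-(tert-butyldimethylsilyl)-1,3-dithiane, via 2-lithio-1,3-dithiane 12 (not isolated)
Conditions: n-BuLi, THF, −30 °C; TBSCl, −78 °C → rt
Reagents that add atoms: tert-butyldimethylsilyl chloride CC(C)(C)[Si](C)(C)Cl
Why: Corey–Seebach metalation of the dithiane followed by C-silylation gives the linchpin reagent.

Step 8
Reactants: 14 ethyl (S)-3-hydroxybutanoate
Product: 15 (3S)-3-hydroxy-N-methoxy-N-methylbutanamide
Conditions: MeNH(OMe)·HCl, i-PrMgCl, THF, −20 → 0 °C
Reagents that add atoms: N,O-dimethylhydroxylamine hydrochloride CNOC.Cl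
Why: Direct aminolysis of the ester by the magnesium amide (Weinreb amide formation); the free hydroxyl is tolerated as its magnesium alkoxide and C21 is not touched.

Step 9
Reactants: 15; 16 2-(3-chloropropyl)-1,3-dioxolane
Product: 19 (6S)-1-(1,3-dioxolan-2-yl)-6-hydroxyheptan-4-one, via Grignard reagent 17 (not isolated), via magnesium hemiaminal chelate 18 (not isolated)
Conditions: 16, Mg, THF, reflux; then 15, 0 °C → rt; NH4Cl (aq)
Reagents that add atoms: none
Why: Weinreb ketone synthesis; one equivalent of Grignard reagent deprotonates the hydroxyl, a second adds once, and the stable chelate releases the ketone only on work-up, forming C18–C19.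

Step 10
Reactants: 19
Product: 22 (2S,4R)-7-(1,3-dioxolan-2-yl)heptane-2,4-diol, via diethylboron chelate 20 (not isolated), via sodium dialkoxyborate 21 (not isolated)
Conditions: Et2BOMe, THF/MeOH (4:1), −78 °C; NaBH4; AcOH; MeOH co-evaporation
Reagents that add atoms: none
Why: Narasaka–Prasad reduction; the six-membered boron chelate of the β-hydroxy ketone is attacked axially by external hydride, so C21 should set C19 as the syn (19R) diol.

Step 11
Reactants: 22
Product: 23 2-[(4R,6S)-4,6-bis(TBSO)heptyl]-1,3-dioxolane
Conditions: TBSCl, imidazole, DMAP (cat.), DMF, 40 °C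
Reagents that add atoms: tert-butyldimethylsilyl chloride CC(C)(C)[Si](C)(C)Cl
Why: Bis-silylation under basic conditions, chosen over a silyl triflate so that the acetal is not activated.

Step 12
Reactants: 23
Product: 24 2-[(4R,6S)-4,6-bis(TBSO)heptyl]-1,3-dithiane
Conditions: HS(CH2)3SH, BF3·OEt2, CH2Cl2, −40 → 0 °C
Reagents that add atoms: propane-1,3-dithiol SCCCS
Why: Lewis-acid transthioacetalisation of the dioxolane; the low temperature is chosen to keep the secondary silyl ethers in place.

Step 13
Reactants: 24; 1 (R)-epichlorohydrin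
Product: 27 2-[(4R,6S)-4,6-bis(TBSO)heptyl]-2-{[(2R)-oxiran-2-yl]methyl}-1,3-dithiane, via 2-lithiodithiane 25 (not isolated), via lithium chloroalkoxide 26 (not isolated)
Conditions: t-BuLi, THF/HMPA (9:1), −78 °C; 1, −78 °C → rt
Reagents that add atoms: none
Why: Corey–Seebach alkylation: the dithiane anion opens 1 at the ring CH2 (forming C14–C15) and the alkoxide then displaces chloride, so C13 keeps the configuration of 1 and appears as the (R)-epoxide.

Step 14
Reactants: 13; 10; 27
Product: 31 2-[(2R,4E,6S)-2,6-bis(TBSO)-4-methylnona-4,8-dien-1-yl]-2-[(2R)-3-{2-[(4R,6S)-4,6-bis(TBSO)heptyl]-1,3-dithian-2-yl}-2-hydroxypropyl]-1,3-dithiane, via lithiated silyl dithiane 28 (not isolated), via lithium alkoxide 29 (not isolated), via Brook carbanion 30 (not isolated)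
Conditions: t-BuLi, Et2O, −78 → −45 °C; 10, −78 → −25 °C; then 27, THF/HMPA, −78 °C → rt
Reagents that add atoms: none
Why: Three-component dithiane linchpin coupling: the anion opens 10 at C10, HMPA then triggers the 1,4-Brook shift of silicon to O9, and the regenerated anion opens 27 at C12. Both epoxides react at CH2, so C9 and C13 are retained and O13 emerges as the only free hydroxyl.

Step 15
Reactants: 31; 32 acryloyl chloride
Product: 33 (2R)-1-{2-[(2R,4E,6S)-2,6-bis(TBSO)-4-methylnona-4,8-dien-1-yl]-1,3-dithian-2-yl}-3-{2-[(4R,6S)-4,6-bis(TBSO)heptyl]-1,3-dithian-2-yl}propan-2-yl prop-2-enoate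
Conditions: i-Pr2NEt, CH2Cl2, −78 → 0 °C
Reagents that add atoms: none
Why: Acylation of the single free secondary alcohol with a small, reactive acid chloride; with both carbonyls still masked there is no β-acyloxy ketone that the amine could eliminate.

Step 16
Reactants: 33
Product: 34 (4S,5E,8R,12R,18R,20S)-4,8,18,20-tetrakis(TBSO)-6-methyl-10,14-dioxohenicosa-1,5-dien-12-yl prop-2-enoate
Conditions: PhI(OCOCF3)2, CaCO3, MeCN/H2O (9:1), 0 °C
Reagents that add atoms: water O
Why: Oxidative hydrolysis of both dithianes with the hypervalent iodine reagent (Stork conditions) is fast at 0 °C and buffered, conditions that should leave the acrylate, the silyl ethers and the alkenes untouched.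

Step 17
Reactants: 34
Product: 35 (3E,6S,7E,10R,14R)-6,10-bis(TBSO)-14-[(6R,8S)-6,8-bis(TBSO)-2-oxononyl]-8-methyl-1-oxacyclotetradeca-3,7-diene-2,12-dione
Conditions: second-generation Hoveyda–Grubbs catalyst RuCl2(H2IMes)(=CH-C6H4-2-OiPr) (10 mol %), 1,4-benzoquinone (20 mol %), CH2Cl2 (1 mM), 40 °C, Ar purge
Reagents that add atoms: none
Why: The phosphine-free ruthenium benzylidene initiates on the monosubstituted C3 vinyl group; the resulting alkylidene adds across the acrylate C=C with ruthenium on the terminal carbon, and cycloreversion of the metallacyclobutane releases the C2=C3 enoate and a ruthenium methylidene that expels ethene. The closest known reaction type is ring-closing metathesis of ω-alkenyl acrylates to macrocyclic 2-enoates. The one ring closes as a 14-membered lactone by joining the terminal alkene carbons C2 and C3, an endocyclic macrocyclisation run near 1 mM so that it outruns oligomerisation. No stereocenter is formed; the E enoate is expected as the less strained isomer, and any Z isomer would converge in step 19. Only the two monosubstituted alkenes must react: C6=C7 is trisubstituted and inert, and C11 and C15 are ketones at this stage, so no 1,1-disubstituted alkene homoallylic to O13 can close a six-membered unsaturated lactone with the acrylate. The absence of free PCy3 avoids phosphine addition to the acrylate and loss of the β-acyloxy group, and benzoquinone suppresses alkene migration by ruthenium hydrides.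

Step 18
Reactants: 35
Product: 36 (3E,6S,7E,10S,14R)-6,10-bis(TBSO)-14-[(6R,8S)-6,8-bis(TBSO)-2-methylidenenonyl]-8-methyl-12-methylidene-1-oxacyclotetradeca-3,7-dien-2-one
Conditions: Zn, CH2Br2, TiCl4, THF/CH2Cl2, 0 °C → rt
Reagents that add atoms: dibromomethane BrCBr
Why: Takai–Lombardo methylenation; the gem-dimetallic reagent is non-basic and selective for ketones over esters, so both β-oxygenated ketones should be converted without elimination at C13 or attack on the enoate lactone.

Step 19
Reactants: 36
Product: 37 (6S,7E,10S,14R)-6,10-bis(TBSO)-14-[(6R,8S)-6,8-bis(TBSO)-2-methylidenenonyl]-8-methyl-12-methylidene-1-oxacyclotetradec-7-en-2-one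
Conditions: [(Ph3P)CuH]6, H2O, toluene, rt
Reagents that add atoms: none
Why: Conjugate reduction with the hexameric copper hydride delivers hydride to C3 of the only electron-poor alkene and the copper enolate is protonated by water; isolated alkenes are inert, and no ketone remains for a reductive aldol.

Step 20
Reactants: 37
Product: 38 (6S,7E,10S,14R)-14-[(6R,8S)-6,8-dihydroxy-2-methylidenenonyl]-6,10-dihydroxy-8-methyl-12-methylidene-1-oxacyclotetradec-7-en-2-one
Conditions: HF·pyridine, pyridine, THF, 0 °C → rt
Reagents that add atoms: none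
Why: Global cleavage of four silyl ethers by buffered fluoride; the buffer is chosen to avoid ionisation of the allylic C5 carbinol and acyl transfer within the 5-hydroxy ester.

## Compound list

1 | (R)-epichlorohydrin, (2R)-2-(chloromethyl)oxirane | ClC[C@H]1CO1 | starting material
2 | (2R)-1-chloropent-4-yn-2-ol | ClC[C@H](O)CC#C | intermediate
3 | alkenylalane: O,C-bis(dimethylaluminium) derivative of (2R,4E)-1-chloro-4-methylpent-4-en-2-ol, aluminium on C5 | ClC[C@H](O[Al](C)C)C/C(C)=C/[Al](C)C | intermediate (not isolated)
4 | lithium alkenylalanate: butyl ate complex of 3 | [Li+].ClC[C@H](O[Al](C)C)C/C(C)=C/[Al-](C)(C)CCCC | intermediate (not isolated)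
5 | (2E,5R)-6-chloro-3-methylhex-2-ene-1,5-diol | ClC[C@H](O)C/C(C)=C/CO | intermediate
6 | (2E)-3-methyl-4-[(2R)-oxiran-2-yl]but-2-en-1-ol | C1[C@H](O1)C/C(C)=C/CO | intermediate
7 | (2E)-3-methyl-4-[(2R)-oxiran-2-yl]but-2-enal | C1[C@H](O1)C/C(C)=C/C=O | intermediate
8 | (4S,5E)-6-methyl-7-[(2R)-oxiran-2-yl]hepta-1,5-dien-4-yl diisopinocampheylborinate | C1[C@H](O1)C/C(C)=C/[C@@H](OB([C@@H]2C[C@@H]3C[C@H]([C@H]2C)C3(C)C)[C@@H]4C[C@@H]5C[C@H]([C@H]4C)C5(C)C)CC=C | intermediate (not isolated)
9 | (4S,5E)-6-methyl-7-[(2R)-oxiran-2-yl]hepta-1,5-dien-4-ol | C1[C@H](O1)C/C(C)=C/[C@@H](O)CC=C | intermediate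
10 | tert-butyl(dimethyl){[(4S,5E)-6-methyl-7-[(2R)-oxiran-2-yl]hepta-1,5-dien-4-yl]oxy}silane (C3–C10 epoxide) | C1[C@H](O1)C/C(C)=C/[C@@H](O[Si](C)(C)C(C)(C)C)CC=C | intermediate
11 | 1,3-dithiane | C1CSCSC1 | starting material
12 | 2-lithio-1,3-dithiane | [Li]C1SCCCS1 | intermediate (not isolated)
13 | 2-(tert-butyldimethylsilyl)-1,3-dithiane | CC(C)(C)[Si](C)(C)C1SCCCS1 | intermediate
14 | ethyl (S)-3-hydroxybutanoate | CCOC(=O)C[C@H](C)O | starting material
15 | (3S)-3-hydroxy-N-methoxy-N-methylbutanamide | C[C@H](O)CC(=O)N(C)OC | intermediate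
16 | 2-(3-chloropropyl)-1,3-dioxolane | ClCCCC1OCCO1 | starting material
17 | [3-(1,3-dioxolan-2-yl)propyl]magnesium chloride | Cl[Mg]CCCC1OCCO1 | intermediate (not isolated)
18 | magnesium hemiaminal chelate from 15 and 17 (configuration at the hemiaminal carbon not controlled) | C[C@H](O[Mg]Cl)CC(O[Mg]Cl)(N(C)OC)CCCC1OCCO1 | intermediate (not isolated)
19 | (6S)-1-(1,3-dioxolan-2-yl)-6-hydroxyheptan-4-one | C[C@H](O)CC(=O)CCCC1OCCO1 | intermediate
20 | O-diethylboryl derivative (boron chelate) of 19 | CCB(CC)O[C@@H](C)CC(=O)CCCC1OCCO1 | intermediate (not isolated)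
21 | sodium cyclic diethyl dialkoxyborate of diol 22 | CC[B-]1(CC)O[C@@H](C)C[C@@H](CCCC2OCCO2)O1.[Na+] | intermediate (not isolated)
22 | (2S,4R)-7-(1,3-dioxolan-2-yl)heptane-2,4-diol | C[C@H](O)C[C@H](O)CCCC1OCCO1 | intermediate
23 | 2-[(4R,6S)-4,6-bis(tert-butyldimethylsilyloxy)heptyl]-1,3-dioxolane | C[C@H](O[Si](C)(C)C(C)(C)C)C[C@H](O[Si](C)(C)C(C)(C)C)CCCC1OCCO1 | intermediate
24 | 2-[(4R,6S)-4,6-bis(tert-butyldimethylsilyloxy)heptyl]-1,3-dithiane | C[C@H](O[Si](C)(C)C(C)(C)C)C[C@H](O[Si](C)(C)C(C)(C)C)CCCC1SCCCS1 | intermediate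
25 | 2-lithio derivative of 24 | C[C@H](O[Si](C)(C)C(C)(C)C)C[C@H](O[Si](C)(C)C(C)(C)C)CCCC1([Li])SCCCS1 | intermediate (not isolated)
26 | lithium (2R)-1-chloro-3-{2-[(4R,6S)-4,6-bis(tert-butyldimethylsilyloxy)heptyl]-1,3-dithian-2-yl}propan-2-olate | C[C@H](O[Si](C)(C)C(C)(C)C)C[C@H](O[Si](C)(C)C(C)(C)C)CCCC1(C[C@@H]([O-])CCl)SCCCS1.[Li+] | intermediate (not isolated)
27 | 2-[(4R,6S)-4,6-bis(tert-butyldimethylsilyloxy)heptyl]-2-{[(2R)-oxiran-2-yl]methyl}-1,3-dithiane (C12–C22 epoxide) | C[C@H](O[Si](C)(C)C(C)(C)C)C[C@H](O[Si](C)(C)C(C)(C)C)CCCC1(C[C@@H]2CO2)SCCCS1 | intermediate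
28 | 2-lithio-2-(tert-butyldimethylsilyl)-1,3-dithiane | CC(C)(C)[Si](C)(C)C1([Li])SCCCS1 | intermediate (not isolated)
29 | lithium alkoxide from 28 and 10 (O9 alkoxide, silicon still on C11) | CC(C)(C)[Si](C)(C)C1(SCCCS1)C[C@H]([O-])C/C(C)=C/[C@@H](O[Si](C)(C)C(C)(C)C)CC=C.[Li+] | intermediate (not isolated)
30 | 2-lithio-2-[(2R,4E,6S)-2,6-bis(tert-butyldimethylsilyloxy)-4-methylnona-4,8-dien-1-yl]-1,3-dithiane (after 1,4-Brook shift) | [Li]C1(SCCCS1)C[C@H](O[Si](C)(C)C(C)(C)C)C/C(C)=C/[C@@H](O[Si](C)(C)C(C)(C)C)CC=C | intermediate (not isolated)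
31 | 2-[(2R,4E,6S)-2,6-bis(TBSO)-4-methylnona-4,8-dien-1-yl]-2-[(2R)-3-{2-[(4R,6S)-4,6-bis(TBSO)heptyl]-1,3-dithian-2-yl}-2-hydroxypropyl]-1,3-dithiane (C3–C22 chain; 5S,9R,13R,19R,21S; O13 free) | C[C@H](O[Si](C)(C)C(C)(C)C)C[C@H](O[Si](C)(C)C(C)(C)C)CCCC1(SCCCS1)C[C@@H](O)CC2(SCCCS2)C[C@H](O[Si](C)(C)C(C)(C)C)C/C(C)=C/[C@@H](O[Si](C)(C)C(C)(C)C)CC=C | intermediate
32 | acryloyl chloride | C=CC(=O)Cl | starting material
33 | acrylate of 31 at O13: (2R)-1-{2-[(2R,4E,6S)-2,6-bis(TBSO)-4-methylnona-4,8-dien-1-yl]-1,3-dithian-2-yl}-3-{2-[(4R,6S)-4,6-bis(TBSO)heptyl]-1,3-dithian-2-yl}propan-2-yl prop-2-enoate | C[C@H](O[Si](C)(C)C(C)(C)C)C[C@H](O[Si](C)(C)C(C)(C)C)CCCC1(SCCCS1)C[C@@H](OC(=O)C=C)CC2(SCCCS2)C[C@H](O[Si](C)(C)C(C)(C)C)C/C(C)=C/[C@@H](O[Si](C)(C)C(C)(C)C)CC=C | intermediate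
34 | (4S,5E,8R,12R,18R,20S)-4,8,18,20-tetrakis(TBSO)-6-methyl-10,14-dioxohenicosa-1,5-dien-12-yl prop-2-enoate (precursor of the key step; ketones at C11 and C15) | O=C(CCC[C@@H](O[Si](C)(C)C(C)(C)C)C[C@H](C)O[Si](C)(C)C(C)(C)C)C[C@@H](OC(=O)C=C)CC(=O)C[C@H](O[Si](C)(C)C(C)(C)C)C/C(C)=C/[C@@H](O[Si](C)(C)C(C)(C)C)CC=C | intermediate
35 | (3E,6S,7E,10R,14R)-6,10-bis(TBSO)-14-[(6R,8S)-6,8-bis(TBSO)-2-oxononyl]-8-methyl-1-oxacyclotetradeca-3,7-diene-2,12-dione (product of the key step) | O=C(CCC[C@@H](O[Si](C)(C)C(C)(C)C)C[C@H](C)O[Si](C)(C)C(C)(C)C)C[C@@H]1CC(=O)C[C@H](O[Si](C)(C)C(C)(C)C)C/C(C)=C/[C@@H](O[Si](C)(C)C(C)(C)C)C/C=C/C(=O)O1 | intermediate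
36 | (3E,6S,7E,10S,14R)-6,10-bis(TBSO)-14-[(6R,8S)-6,8-bis(TBSO)-2-methylidenenonyl]-8-methyl-12-methylidene-1-oxacyclotetradeca-3,7-dien-2-one | C=C(CCC[C@@H](O[Si](C)(C)C(C)(C)C)C[C@H](C)O[Si](C)(C)C(C)(C)C)C[C@@H]1CC(=C)C[C@H](O[Si](C)(C)C(C)(C)C)C/C(C)=C/[C@@H](O[Si](C)(C)C(C)(C)C)C/C=C/C(=O)O1 | intermediate
37 | (6S,7E,10S,14R)-6,10-bis(TBSO)-14-[(6R,8S)-6,8-bis(TBSO)-2-methylidenenonyl]-8-methyl-12-methylidene-1-oxacyclotetradec-7-en-2-one | C=C(CCC[C@@H](O[Si](C)(C)C(C)(C)C)C[C@H](C)O[Si](C)(C)C(C)(C)C)C[C@@H]1CC(=C)C[C@H](O[Si](C)(C)C(C)(C)C)C/C(C)=C/[C@@H](O[Si](C)(C)C(C)(C)C)CCCC(=O)O1 | intermediate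
38 | (6S,7E,10S,14R)-14-[(6R,8S)-6,8-dihydroxy-2-methylidenenonyl]-6,10-dihydroxy-8-methyl-12-methylidene-1-oxacyclotetradec-7-en-2-one (macrolide numbering 5S,9S,13R,19R,21S) | C=C(CCC[C@@H](O)C[C@H](C)O)C[C@@H]1CC(=C)C[C@H](O)C/C(C)=C/[C@@H](O)CCCC(=O)O1 | target

## Step count and least certain steps

Total: 20 steps. Longest linear sequence: 13 steps (steps 8–13 then 14–20 from ethyl (S)-3-hydroxybutanoate 14; equally steps 1–6 then 14–20 from (R)-epichlorohydrin 1).

**Step 17 (key step).** The most likely failure is intermolecular metathesis (dimers and oligomers) if the open chain does not fold for closure, together with catalyst decay before conversion is complete and alkene migration by ruthenium hydrides. The fallback forms C2=C3 between molecules and closes the ring at the ester bond. It sets out from 31. Unmasking with PhI(OCOCF3)2 gives the hydroxy diketone F1. Cross-metathesis of its vinyl group with acrylic acid under the same ruthenium catalyst gives the (E)-seco acid F2. Lactonisation onto O13 with 2-methyl-6-nitrobenzoic anhydride and DMAP at high dilution returns to the route at 35.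

**Step 2.** Closure of the aluminium or lithium chloroalkoxide to an epoxide and its opening at the alanate stage, or incomplete hydroxymethylation, would erode the yield. The fallback sets out from 2. Carboalumination is quenched with iodine to give vinyl iodide F3. K2CO3 in methanol closes it to the iodo epoxide F4. Formylation with Pd(PPh3)4 (zerovalent palladium), CO and Bu3SnH gives 7, where the route is rejoined.

**Step 14.** Premature silyl migration, proton quench of the second anion or a second addition to epoxide 10 would give mixtures. The fallback is the stepwise sequence from 11 and 10. 2-Lithio-1,3-dithiane 12 opens 10 to the dithiane alcohol F5. Silylation gives the bis-silyl ether F6. Metalation with t-BuLi in THF/HMPA and addition of 27 returns to 31.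

**Step 16.** Loss of acrylic acid by β-elimination once both flanking ketones are free, or oxidation at the electron-rich C6=C7 alkene, are the main dangers. The fallback shortens the lifetime of the open-chain β-acyloxy diketone. It sets out from 33, closes the ring first with the thioacetals in place to give the macrocyclic bis-dithiane enoate F7, and then unmasks on the ring to rejoin at 35, which is taken on directly to step 18.

**Step 18.** Ring opening by β-elimination at C13, or incomplete reaction at the more hindered ring ketone, may occur. The fallback replaces the titanium carbenoid by a Peterson sequence from 35. Addition of Me3SiCH2Li/CeCl3 to both ketones gives the bis(β-hydroxysilane) F8. Elimination in NaOAc-buffered acetic acid returns to 36.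

**Step 20.** Acyl migration from O13 to the liberated O5 (contraction to a six-membered lactone) or ionisation of the allylic C5 carbinol may occur during the long exposure needed for four secondary silyl ethers. The fallback inverts the last two steps from 36. Desilylation is done while the E-C2=C3 bond still prevents O5 from reaching C1, giving the tetraol enoate F9. Conjugate reduction with [(Ph3P)CuH]6 under neutral conditions then gives 38.

## Further compounds

F1 | step 17 | (4S,5E,8R,12R,18R,20S)-4,8,18,20-tetrakis(TBSO)-12-hydroxy-6-methylhenicosa-1,5-diene-10,14-dione | O=C(CCC[C@@H](O[Si](C)(C)C(C)(C)C)C[C@H](C)O[Si](C)(C)C(C)(C)C)C[C@@H](O)CC(=O)C[C@H](O[Si](C)(C)C(C)(C)C)C/C(C)=C/[C@@H](O[Si](C)(C)C(C)(C)C)CC=C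
F2 | step 17 | (2E,5S,6E,9R,13R,19R,21S)-5,9,19,21-tetrakis(TBSO)-13-hydroxy-7-methyl-11,15-dioxodocosa-2,6-dienoic acid | O=C(CCC[C@@H](O[Si](C)(C)C(C)(C)C)C[C@H](C)O[Si](C)(C)C(C)(C)C)C[C@@H](O)CC(=O)C[C@H](O[Si](C)(C)C(C)(C)C)C/C(C)=C/[C@@H](O[Si](C)(C)C(C)(C)C)C/C=C/C(=O)O
F3 | step 2 | (2R,4E)-1-chloro-5-iodo-4-methylpent-4-en-2-ol | ClC[C@H](O)C/C(C)=C/I
F4 | step 2 | (2R)-2-[(2E)-3-iodo-2-methylprop-2-en-1-yl]oxirane | C1[C@H](O1)C/C(C)=C/I
F5 | step 14 | (2R,4E,6S)-6-(tert-butyldimethylsilyloxy)-1-(1,3-dithian-2-yl)-4-methylnona-4,8-dien-2-ol | S1CCCSC1C[C@H](O)C/C(C)=C/[C@@H](O[Si](C)(C)C(C)(C)C)CC=C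
F6 | step 14 | 2-[(2R,4E,6S)-2,6-bis(tert-butyldimethylsilyloxy)-4-methylnona-4,8-dien-1-yl]-1,3-dithiane | S1CCCSC1C[C@H](O[Si](C)(C)C(C)(C)C)C/C(C)=C/[C@@H](O[Si](C)(C)C(C)(C)C)CC=C
F7 | step 16 | 14-membered (2E)-enoate lactone of 33 with C11 and C15 still as 1,3-dithianes (5S,9R,13R,19R,21S) | C[C@H](O[Si](C)(C)C(C)(C)C)C[C@H](O[Si](C)(C)C(C)(C)C)CCCC1(SCCCS1)C[C@@H]2CC3(SCCCS3)C[C@H](O[Si](C)(C)C(C)(C)C)C/C(C)=C/[C@@H](O[Si](C)(C)C(C)(C)C)C/C=C/C(=O)O2
F8 | step 18 | bis(β-hydroxysilane) from 35: C11 and C15 as tertiary carbinols bearing CH2SiMe3 (epimer mixtures at C11 and C15) | C[Si](C)(C)CC(O)(CCC[C@@H](O[Si](C)(C)C(C)(C)C)C[C@H](C)O[Si](C)(C)C(C)(C)C)C[C@@H]1CC(O)(C[Si](C)(C)C)C[C@H](O[Si](C)(C)C(C)(C)C)C/C(C)=C/[C@@H](O[Si](C)(C)C(C)(C)C)C/C=C/C(=O)O1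
F9 | step 20 | (3E,6S,7E,10S,14R)-14-[(6R,8S)-6,8-dihydroxy-2-methylidenenonyl]-6,10-dihydroxy-8-methyl-12-methylidene-1-oxacyclotetradeca-3,7-dien-2-one | C=C(CCC[C@@H](O)C[C@H](C)O)C[C@@H]1CC(=C)C[C@H](O)C/C(C)=C/[C@@H](O)C/C=C/C(=O)O1
A1 | alternative 1 | C1–C22 chain with C11 dithiane, O9 silylated, O13 free, C1 as PMB ether | C=C(CCC[C@@H](O[Si](C)(C)C(C)(C)C)C[C@H](C)O[Si](C)(C)C(C)(C)C)C[C@@H](O)CC1(SCCCS1)C[C@H](O[Si](C)(C)C(C)(C)C)C/C(C)=C/[C@@H](O[Si](C)(C)C(C)(C)C)CCCCOCc2ccc(OC)cc2
A2 | alternative 1 | C1–C10 epoxide with C1 PMB ether and O5 silyl ether | C1[C@H](O1)C/C(C)=C/[C@@H](O[Si](C)(C)C(C)(C)C)CCCCOCc2ccc(OC)cc2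
A3 | alternative 1 | C12–C22 epoxide with C15 methylene | C=C(CCC[C@@H](O[Si](C)(C)C(C)(C)C)C[C@H](C)O[Si](C)(C)C(C)(C)C)C[C@@H]1CO1
A4 | alternative 2 | 14-membered cycloalkyne lactone (C6≡C7) | C=C(CCC[C@@H](O[Si](C)(C)C(C)(C)C)C[C@H](C)O[Si](C)(C)C(C)(C)C)C[C@@H]1CC(=C)C[C@H](O[Si](C)(C)C(C)(C)C)CC#C[C@@H](O[Si](CC)(CC)CC)CCCC(=O)O1
A5 | alternative 2 | diyne ester with methyl-capped alkynes at C6 and C7 | C=C(CCC[C@@H](O[Si](C)(C)C(C)(C)C)C[C@H](C)O[Si](C)(C)C(C)(C)C)C[C@H](CC(=C)C[C@H](O[Si](C)(C)C(C)(C)C)CC#CC)OC(=O)CCC[C@H](O[Si](CC)(CC)CC)C#CC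
A6 | alternative 3 | tris-silylated macrolide with free C5 hydroxyl | C=C(CCC[C@@H](O[Si](C)(C)C(C)(C)C)C[C@H](C)O[Si](C)(C)C(C)(C)C)C[C@@H]1CC(=C)C[C@H](O[Si](C)(C)C(C)(C)C)C/C(C)=C/[C@@H](O)CCCC(=O)O1
A7 | alternative 3 | ynal ester: O13 5-oxopentanoate with terminal C6≡C7 alkyne | C=C(CCC[C@@H](O[Si](C)(C)C(C)(C)C)C[C@H](C)O[Si](C)(C)C(C)(C)C)C[C@H](CC(=C)C[C@H](O[Si](C)(C)C(C)(C)C)CC#C)OC(=O)CCCC=O
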